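**Plan**

1. Labels: cyclopentanone C1 (C=O), C2, C3, C4 (quaternary, CH3), C5 (CH bearing the cyclopropane); C9′ = benzylic CH; C1″ = isobutyl CH2; Ca/Cb = cyclopropane CH carbons (Ca carries the oxobutyl chain, Cb is bonded to C5).
2. Cuts, in retrosynthetic order: the two aryl–CHO bonds and the benzyl/dioxolane masks; the C1 carbonyl (back to a C5=C1 alkene); C5–Cb (cross-coupling); C5–C1 (aldehyde C5–H added across an allyl group); C4–CH3 and C9′–C1″ (conjugate addition, then enolate methylation); Ca–CH2 (carbometalation of 3,3-dimethylcyclopropene).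
3. Enabling feature: C9′ and C4 are the β- and α-carbons of acyl carbon C5, and C9′ sits on an aryl carbon whose ortho neighbour carries oxygen. Tying that oxygen to C5 closes a six-membered lactone (O, C5, C4, C9′, two aryl carbons), so both centres lie in a rigid coumarin/dihydrocoumarin ring.
4. Forward order: coumarin ring (Perkin) → key step on that ring (no ring formed) → lactone opened to the aldehyde → cyclopentanone ring by rhodium hydroacylation → cyclopropane (made separately from a Bamford–Stevens cyclopropene) joined by Negishi coupling → C1 oxygenation, debenzylation, diformylation.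
5. Stereochemistry: C9′ from the chiral copper catalyst; C4 from methylation of the lactone enolate anti to the new isobutyl group; Ca and Cb from enantioselective syn-carbomagnesiation and stereoretentive coupling; C5 by equilibration next to the C1 ketone.

Key step: step 3

Remark: the ligand antipode named in step 10, (R,SP)-Josiphos = (R)-1-[(SP)-2-(diphenylphosphino)ferrocenyl]ethyldicyclohexylphosphine, is nominal and would be fixed on a model substrate so that the drawn configurations result; the Josiphos enantiomer for step 3 would also be chosen on a model substrate; the C5 configuration of the target (cyclopropyl trans to the large C9′ group on C4) is assumed to be the thermodynamically preferred one at this epimerisable centre.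

**Route**

Step 1
Reactants: 1 3,5-bis(benzyloxy)phenol
Product: 2 4,6-bis(benzyloxy)-2-hydroxybenzaldehyde
Conditions: (CH2O)n, MgCl2, Et3N, MeCN, reflux
Reagents that add atoms: formaldehyde (as paraformaldehyde), C=O
Why: Magnesium-mediated ortho-formylation of a phenol (Casnati–Skattebøl), in which the magnesium phenoxide directs formaldehyde to one of the two equivalent ortho positions and a second formaldehyde oxidises the benzylic alkoxide, so a single salicylaldehyde should result.

Step 2
Reactants: 2 4,6-bis(benzyloxy)-2-hydroxybenzaldehyde; 3 pent-4-enoic anhydride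
Product: 4 3-allyl-5,7-bis(benzyloxy)coumarin
Conditions: Et3N, neat, 130 °C
Reagents that add atoms: pent-4-enoic anhydride, C=CCCC(=O)OC(=O)CCC=C
Why: Perkin condensation, in which O-acylation of the salicylaldehyde is followed by base-mediated intramolecular aldol condensation and lactonisation, as in the preparation of 3-alkylcoumarins from propionic or butyric anhydride, the isolated terminal alkene being inert to triethylamine.

Step 3
Reactants: 4 3-allyl-5,7-bis(benzyloxy)coumarin; 5 isobutylmagnesium bromide (in Et2O); 6 iodomethane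
Product: 9 (3R,4R)-3-allyl-5,7-bis(benzyloxy)-4-isobutyl-3-methylchroman-2-one, via silyl ketene acetal 7 (not isolated), via lithium enolate 8 (not isolated)
Conditions: CuBr·SMe2 (10 mol %), Josiphos (12 mol %, of the handedness that delivers (4R)-7), Me3SiOTf, tBuOMe, −78 °C; then MeLi, THF, −78 → −20 °C; then 6, DMPU, −78 → 0 °C
Reagents that add atoms: isobutylmagnesium bromide, CC(C)C[Mg]Br; iodomethane, CI
Why: Me3SiOTf silylates the lactone carbonyl and turns the donor-substituted, C3-alkylated coumarin (a poor Michael acceptor) into a 2-silyloxybenzopyrylium ion that the 5,7-benzyloxy groups stabilise, and the Josiphos-bound alkylcopper species generated from 5 transfers isobutyl to C4 of the heterocycle (π-complex, trivalent copper σ-allyl, reductive elimination) to give silyl ketene acetal 7 and the C9′–C1″ bond; MeLi then cleaves the O–Si bond and lithium enolate 8 is C-methylated by 6, forming the C4–CH3 bond. The closest known reactions are the copper/ferrocenyl-diphosphine-catalysed enantioselective conjugate addition of Grignard reagents to coumarins, its Lewis-acid-assisted variants for weakly electrophilic acceptors, and the regeneration and alkylation of enolates from silyl enol ethers; the present coumarin is a more hindered and more electron-rich member of that substrate class. No ring is closed and the lactone ring stays intact. C9′ is set by the chiral copper catalyst, which selects the enantioface of the C3=C4 bond of the coumarin; quaternary C4 is set by the substrate, because in the half-chair enolate the isobutyl group is pseudoaxial (it avoids the peri 5-benzyloxy group) and screens one face, so MeI enters trans to it and the allyl group ends cis to isobutyl. The step needs 1,4- over 1,2-addition (copper catalysis at −78 °C, the carbonyl carbon carrying the silyloxy group next to a substituted C3), catalysed over uncatalysed addition (slow background reaction of the Grignard reagent at −78 °C in a weakly coordinating ether) and C- over O-methylation (lithium enolate, soft electrophile).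

Step 4
Reactants: 9 (3R,4R)-3-allyl-5,7-bis(benzyloxy)-4-isobutyl-3-methylchroman-2-one
Product: 10 (3R,4R)-3-allyl-5,7-bis(benzyloxy)-4-isobutyl-3-methylchroman-2-ol (lactol; both anomers)
Conditions: iBu2AlH, toluene, −78 °C; aq. potassium sodium tartrate (KNaC4H4O6)
Reagents that add atoms: none
Why: Lactone-to-lactol reduction with iBu2AlH, which stops at the aluminium hemiacetal at −78 °C, the neopentyl position of the carbonyl further disfavouring over-reduction, and the new lactol carbon forms as an inconsequential anomeric mixture.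

Step 5
Reactants: 10 lactol
Product: 11 (2R)-2-methyl-2-{(1R)-3-methyl-1-[2,4,6-tris(benzyloxy)phenyl]butyl}pent-4-enal
Conditions: BnBr, K2CO3, DMF, 25 °C
Reagents that add atoms: benzyl bromide, BrCc1ccccc1
Why: Williamson etherification of the ring-opened tautomer, whose phenoxide is the most acidic and most nucleophilic oxygen under carbonate base, so benzylation should drain the lactol/hydroxy-aldehyde equilibrium to the aldehyde, which cannot enolise because its α-carbon (C4) is quaternary.

Step 6
Reactants: 11 pentenal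
Product: 12 (2R)-2-methyl-2-{(1R)-3-methyl-1-[2,4,6-tris(benzyloxy)phenyl]butyl}cyclopentan-1-one
Conditions: [Rh(nbd)(dppe)]BF4 (5 mol %; nbd = norbornadiene, dppe = 1,2-bis(diphenylphosphino)ethane; pre-treated with H2), CH2Cl2, 25 → 40 °C
Reagents that add atoms: none
Why: Intramolecular hydroacylation of a 4-pentenal catalysed by cationic monovalent rhodium (oxidative addition of the aldehyde C–H, alkene insertion, reductive elimination), which forms the C5–C1 bond and the five-membered ketone, a reaction that tolerates quaternary α-carbons and touches no stereocentre.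

Step 7
Reactants: 12 cyclopentanone
Product: 13 (5R)-5-methyl-5-{(1S)-3-methyl-1-[2,4,6-tris(benzyloxy)phenyl]butyl}cyclopent-1-en-1-yl trifluoromethanesulfonate
Conditions: KN(SiMe3)2, THF, −78 °C; then PhNTf2, −78 → 0 °C
Reagents that add atoms: N-phenylbis(trifluoromethanesulfonimide), O=S(=O)(N(c1ccccc1)S(=O)(=O)C(F)(F)F)C(F)(F)F
Why: Enolate O-triflation, regiochemically unambiguous because only C1 carries α-hydrogens (C4 is quaternary), so a single enol triflate with the C5=C1 double bond should form.

Step 8
Reactants: 14 3-methylbut-2-enal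
Product: 15 3-methylbut-2-enal p-toluenesulfonylhydrazone
Conditions: TsNHNH2, MeOH, 25 °C
Reagents that add atoms: p-toluenesulfonohydrazide, Cc1ccc(cc1)S(=O)(=O)NN
Why: Condensation of an aldehyde with a sulfonylhydrazide (hydrazone formation), which is fast for unhindered enals and gives a crystalline product.

Step 9
Reactants: 15 tosylhydrazone
Product: 18 3,3-dimethylcyclopropene, via sodium tosylhydrazonide 16 (not isolated), via 1-diazo-3-methylbut-2-ene 17 (not isolated)
Conditions: NaOMe, diglyme, 25 °C; then 130–150 °C, product distilled into a −78 °C trap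
Reagents that add atoms: none
Why: Bamford–Stevens reaction in its cyclopropene-forming variant, in which the salt loses sulfinate, the vinyldiazoalkane loses N2 and the vinylcarbene closes onto the β-carbon, the volatile cyclopropene leaving the hot mixture as it forms.

Step 10
Reactants: 19 2-(2-bromoethyl)-2-methyl-1,3-dioxolane; 18 3,3-dimethylcyclopropene
Product: 22 bromo{(1S,3S)-2,2-dimethyl-3-[2-(2-methyl-1,3-dioxolan-2-yl)ethyl]cyclopropyl}zinc (cis; THF solution used directly), via Grignard reagent 20 (not isolated), via cyclopropylmagnesium bromide 21 (not isolated)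
Conditions: Mg, THF, 25 °C; then 18, CuBr·SMe2 (5 mol %), (R,SP)-Josiphos (6 mol %), Et2O–toluene, −30 °C; then ZnBr2, THF, −30 → 0 °C
Reagents that add atoms: zinc bromide, Br[Zn]Br
Why: Copper-catalysed enantioselective carbomagnesiation of a 3,3-disubstituted cyclopropene, in which syn addition across the strained double bond places the chain and the metal cis, the chiral diphosphine–copper complex chooses which of the two enantiotopic faces of an olefinic carbon receives the alkyl group (Ca and Cb set together), and the configurationally stable cyclopropylmagnesium is transmetalated to zinc with retention.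

Step 11
Reactants: 13 enol triflate; 22 cis-cyclopropylzinc bromide
Product: 23 2-{2-[(1R,3S)-2,2-dimethyl-3-[(5R)-5-methyl-5-{(1S)-3-methyl-1-[2,4,6-tris(benzyloxy)phenyl]butyl}cyclopent-1-en-1-yl]cyclopropyl]ethyl}-2-methyl-1,3-dioxolane
Conditions: Pd2(dba)3 (2.5 mol %), SPhos (10 mol %), LiCl, THF, 50 °C
Reagents that add atoms: none
Why: Negishi coupling of an alkenyl triflate with a secondary cyclopropylzinc halide under zerovalent palladium catalysis, which proceeds with retention at the cyclopropyl carbon (so the cis relationship and both cyclopropane centres are carried over) and is free of β-hydride elimination because the nucleophile is a cyclopropyl group.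

Step 12
Reactants: 23 vinylcyclopropane
Product: 24 (1S,2S,3R)-2-{(1R,3R)-2,2-dimethyl-3-[2-(2-methyl-1,3-dioxolan-2-yl)ethyl]cyclopropyl}-3-methyl-3-{(1S)-3-methyl-1-[2,4,6-tris(benzyloxy)phenyl]butyl}cyclopentan-1-ol (expected major isomer)
Conditions: BH3·THF, THF, 0 → 25 °C; then NaOH, H2O2, 0 → 25 °C
Reagents that add atoms: hydrogen peroxide, OO
Why: Brown hydroboration–oxidation, in which boron adds to the less substituted C1 and hydrogen to C5 in a syn fashion, expected on the ring face cis to the C4 methyl and away from the bulky C9′ substituent, and oxidation with retention gives the C1 alcohol; the C1 and C5 configurations formed here are provisional (C1 is oxidised and C5 equilibrated in step 13).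

Step 13
Reactants: 24 cyclopentanol
Product: 26 (2R,3R)-2-{(1R,3R)-2,2-dimethyl-3-[2-(2-methyl-1,3-dioxolan-2-yl)ethyl]cyclopropyl}-3-methyl-3-{(1S)-3-methyl-1-[2,4,6-tris(benzyloxy)phenyl]butyl}cyclopentan-1-one, via C5-epimeric ketone 25 (not isolated)
Conditions: Dess–Martin periodinane, pyridine, CH2Cl2, 0 → 25 °C; then NaOMe (cat.), MeOH–THF, 40 °C
Reagents that add atoms: none
Why: Dess–Martin oxidation gives the C1 ketone and base-catalysed enolisation (epimerisation α to a ketone) should equilibrate C5 to the isomer with the cyclopropyl group trans to the large C9′ substituent and cis to the C4 methyl, which is the configuration of the target.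

Step 14
Reactants: 26 tris(benzyl ether) ketone
Product: 27 (2R,3R)-2-{(1R,3R)-2,2-dimethyl-3-[2-(2-methyl-1,3-dioxolan-2-yl)ethyl]cyclopropyl}-3-methyl-3-[(1S)-3-methyl-1-(2,4,6-trihydroxyphenyl)butyl]cyclopentan-1-one
Conditions: H2 (1 atm), Pd/C, EtOAc, 25 °C
Reagents that add atoms: none
Why: Catalytic hydrogenolysis of benzyl aryl ethers, carried out while no alkene or aldehyde is present, with the alkylcyclopropane, the ketone and the dioxolane inert under these neutral conditions.

Step 15
Reactants: 27 triphenol
Product: 29 Macrocarpal N, via bis(iminium) salt 28 (not isolated)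
Conditions: POCl3, DMF, EtOAc, 0 → 25 °C; then H2O–THF, 25 → 40 °C
Reagents that add atoms: N,N-dimethylformamide, CN(C)C=O; water, O
Why: Vilsmeier–Haack formylation, in which the free phloroglucinol ring, far more nucleophilic than the enolisable C1 ketone, should be attacked by the chloroiminium ion at both of its free positions, and the aqueous acid formed on quenching hydrolyses the two iminium groups and the dioxolane in the same operation.

**Compound list**

1 | 3,5-bis(benzyloxy)phenol | Oc1cc(OCc2ccccc2)cc(OCc2ccccc2)c1 | starting material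
2 | 4,6-bis(benzyloxy)-2-hydroxybenzaldehyde | O=Cc1c(O)cc(OCc2ccccc2)cc1OCc1ccccc1 | intermediate
3 | pent-4-enoic anhydride | C=CCCC(=O)OC(=O)CCC=C | starting material
4 | 3-allyl-5,7-bis(benzyloxy)-2H-chromen-2-one (3-allyl-5,7-bis(benzyloxy)coumarin) | C=CCC1=Cc2c(OCc3ccccc3)cc(OCc3ccccc3)cc2OC1=O | intermediate
5 | isobutylmagnesium bromide | CC(C)C[Mg]Br | starting material
6 | iodomethane | CI | starting material
7 | (4R)-3-allyl-5,7-bis(benzyloxy)-4-isobutyl-2-(trimethylsilyloxy)-4H-chromene | C=CCC1=C(O[Si](C)(C)C)Oc2cc(OCc3ccccc3)cc(OCc3ccccc3)c2[C@H]1CC(C)C | intermediate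
8 | lithium enolate of (4R)-3-allyl-5,7-bis(benzyloxy)-4-isobutylchroman-2-one | C=CCC1=C(O[Li])Oc2cc(OCc3ccccc3)cc(OCc3ccccc3)c2[C@H]1CC(C)C | intermediate
9 | (3R,4R)-3-allyl-5,7-bis(benzyloxy)-4-isobutyl-3-methylchroman-2-one (methyl trans, allyl cis to isobutyl) | O=C1Oc2cc(OCc3ccccc3)cc(OCc3ccccc3)c2[C@@H](CC(C)C)[C@@]1(C)CC=C | intermediate
10 | (3R,4R)-3-allyl-5,7-bis(benzyloxy)-4-isobutyl-3-methylchroman-2-ol (anomeric mixture) | OC1Oc2cc(OCc3ccccc3)cc(OCc3ccccc3)c2[C@@H](CC(C)C)[C@@]1(C)CC=C | intermediate
11 | (2R)-2-methyl-2-{(1R)-3-methyl-1-[2,4,6-tris(benzyloxy)phenyl]butyl}pent-4-enal | C=CC[C@@](C)(C=O)[C@H](CC(C)C)c1c(OCc2ccccc2)cc(OCc2ccccc2)cc1OCc1ccccc1 | intermediate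
12 | (2R)-2-methyl-2-{(1R)-3-methyl-1-[2,4,6-tris(benzyloxy)phenyl]butyl}cyclopentan-1-one | O=C1CCC[C@]1(C)[C@H](CC(C)C)c1c(OCc2ccccc2)cc(OCc2ccccc2)cc1OCc1ccccc1 | intermediate
13 | (5R)-5-methyl-5-{(1S)-3-methyl-1-[2,4,6-tris(benzyloxy)phenyl]butyl}cyclopent-1-en-1-yl trifluoromethanesulfonate | O=S(=O)(OC1=CCC[C@]1(C)[C@H](CC(C)C)c1c(OCc2ccccc2)cc(OCc2ccccc2)cc1OCc1ccccc1)C(F)(F)F | intermediate
14 | 3-methylbut-2-enal | CC(C)=CC=O | starting material
15 | 3-methylbut-2-enal p-toluenesulfonylhydrazone | CC(C)=CC=NNS(=O)(=O)c1ccc(C)cc1 | intermediate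
16 | sodium salt of tosylhydrazone 15 | CC(C)=CC=N[N-]S(=O)(=O)c1ccc(C)cc1.[Na+] | intermediate
17 | 1-diazo-3-methylbut-2-ene | CC(C)=CC=[N+]=[N-] | intermediate
18 | 3,3-dimethylcyclopropene | CC1(C)C=C1 | intermediate
19 | 2-(2-bromoethyl)-2-methyl-1,3-dioxolane | CC1(CCBr)OCCO1 | starting material
20 | [2-(2-methyl-1,3-dioxolan-2-yl)ethyl]magnesium bromide | CC1(CC[Mg]Br)OCCO1 | intermediate
21 | bromo{(1S,3S)-2,2-dimethyl-3-[2-(2-methyl-1,3-dioxolan-2-yl)ethyl]cyclopropyl}magnesium (cis) | CC1(CC[C@@H]2[C@H]([Mg]Br)C2(C)C)OCCO1 | intermediate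
22 | bromo{(1S,3S)-2,2-dimethyl-3-[2-(2-methyl-1,3-dioxolan-2-yl)ethyl]cyclopropyl}zinc (cis) | CC1(CC[C@@H]2[C@H]([Zn]Br)C2(C)C)OCCO1 | intermediate
23 | 2-{2-[(1R,3S)-2,2-dimethyl-3-[(5R)-5-methyl-5-{(1S)-3-methyl-1-[2,4,6-tris(benzyloxy)phenyl]butyl}cyclopent-1-en-1-yl]cyclopropyl]ethyl}-2-methyl-1,3-dioxolane (cis-cyclopropane) | CC1(CC[C@@H]2[C@H](C3=CCC[C@]3(C)[C@H](CC(C)C)c3c(OCc4ccccc4)cc(OCc4ccccc4)cc3OCc3ccccc3)C2(C)C)OCCO1 | intermediate
24 | (1S,2S,3R)-2-{(1R,3R)-2,2-dimethyl-3-[2-(2-methyl-1,3-dioxolan-2-yl)ethyl]cyclopropyl}-3-methyl-3-{(1S)-3-methyl-1-[2,4,6-tris(benzyloxy)phenyl]butyl}cyclopentan-1-ol | CC1(CC[C@@H]2[C@H]([C@@H]3[C@@H](O)CC[C@]3(C)[C@H](CC(C)C)c3c(OCc4ccccc4)cc(OCc4ccccc4)cc3OCc3ccccc3)C2(C)C)OCCO1 | intermediate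
25 | (2S,3R)-2-{(1R,3R)-2,2-dimethyl-3-[2-(2-methyl-1,3-dioxolan-2-yl)ethyl]cyclopropyl}-3-methyl-3-{(1S)-3-methyl-1-[2,4,6-tris(benzyloxy)phenyl]butyl}cyclopentan-1-one (C5 epimer of 26) | CC1(CC[C@@H]2[C@H]([C@@H]3C(=O)CC[C@]3(C)[C@H](CC(C)C)c3c(OCc4ccccc4)cc(OCc4ccccc4)cc3OCc3ccccc3)C2(C)C)OCCO1 | intermediate
26 | (2R,3R)-2-{(1R,3R)-2,2-dimethyl-3-[2-(2-methyl-1,3-dioxolan-2-yl)ethyl]cyclopropyl}-3-methyl-3-{(1S)-3-methyl-1-[2,4,6-tris(benzyloxy)phenyl]butyl}cyclopentan-1-one | CC1(CC[C@@H]2[C@H]([C@H]3C(=O)CC[C@]3(C)[C@H](CC(C)C)c3c(OCc4ccccc4)cc(OCc4ccccc4)cc3OCc3ccccc3)C2(C)C)OCCO1 | intermediate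
27 | (2R,3R)-2-{(1R,3R)-2,2-dimethyl-3-[2-(2-methyl-1,3-dioxolan-2-yl)ethyl]cyclopropyl}-3-methyl-3-[(1S)-3-methyl-1-(2,4,6-trihydroxyphenyl)butyl]cyclopentan-1-one | CC1(CC[C@@H]2[C@H]([C@H]3C(=O)CC[C@]3(C)[C@H](CC(C)C)c3c(O)cc(O)cc3O)C2(C)C)OCCO1 | intermediate
28 | bis(N,N-dimethyliminium) dichloride formed from 27 (ArCH=NMe2+ at both free ring positions) | CC1(CC[C@@H]2[C@H]([C@H]3C(=O)CC[C@]3(C)[C@H](CC(C)C)c3c(O)c(C=[N+](C)C)c(O)c(C=[N+](C)C)c3O)C2(C)C)OCCO1.[Cl-].[Cl-] | intermediate
29 | Macrocarpal N, 2,4,6-trihydroxy-5-{(1S)-3-methyl-1-[(1R,2R)-1-methyl-2-[(1R,3R)-2,2-dimethyl-3-(3-oxobutyl)cyclopropyl]-3-oxocyclopentyl]butyl}benzene-1,3-dicarbaldehyde | CC(=O)CC[C@@H]1[C@H]([C@H]2C(=O)CC[C@]2(C)[C@H](CC(C)C)c2c(O)c(C=O)c(O)c(C=O)c2O)C1(C)C | target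

**Step count and risks**

Total step count: 15. Longest linear sequence: 12 steps (1 → 29 through steps 1–7 and 11–15); the cyclopropylzinc branch (steps 8–10) is 3 steps.

Steps most likely to fail:

1. Step 3. The conjugate transfer of isobutyl to a trisubstituted, donor-substituted coumarin may be too slow. The Grignard reagent may instead attack the silylated carbonyl carbon directly or add without the catalyst, which would erode enantioselectivity. C-methylation of the fully substituted enolate may be incomplete. Fallback (sets out from 1, returns at 9): the isobutyl group is built into the coumarin and C9′ is created by hydride transfer instead of alkyl transfer. Pechmann condensation of 1 with ethyl 5-methyl-3-oxohexanoate (InCl3 cat., 60 °C) would give 5,7-bis(benzyloxy)-4-isobutylcoumarin F1. Asymmetric copper hydride 1,4-reduction (Cu(OAc)2·H2O, (R)-DTBM-SEGPHOS or its antipode, (EtO)2MeSiH, tBuOH, toluene), a reaction established for 4-substituted coumarins, would give (4S)-5,7-bis(benzyloxy)-4-isobutylchroman-2-one F2. Deprotonation (LiN(SiMe3)2, THF, −78 °C) and allylation with allyl bromide trans to the isobutyl group would give (3S,4S)-3-allyl-5,7-bis(benzyloxy)-4-isobutylchroman-2-one F3. A second deprotonation (LiN(iPr)2) produces the lithium enolate 8 of the main route, and MeI/DMPU would return 9 with the same anti selectivity.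

2. Step 11. Transmetalation and reductive elimination between a triflate carbon next to a quaternary centre and a cyclopropyl carbon flanked by a gem-dimethyl group and a cis substituent may be too slow. Hydrolysis or reduction of the triflate and protodemetalation of the zinc reagent would then take over. Fallback (sets out from ketone 12 and the cyclopropylmagnesium bromide 21 of step 10, returns at 23): carbonyl addition and dehydration replace the cross-coupling. Addition of 21 to 12 in the presence of anhydrous CeCl3 (THF, −78 → 0 °C; organocerium addition to a hindered, enolisable ketone, retention at Cb) would give the tertiary cyclopropylcarbinol (2R)-1-{(1S,3R)-2,2-dimethyl-3-[2-(2-methyl-1,3-dioxolan-2-yl)ethyl]cyclopropyl}-2-methyl-2-{(1S)-3-methyl-1-[2,4,6-tris(benzyloxy)phenyl]butyl}cyclopentan-1-ol F4. Syn-dehydration with the Burgess reagent (benzene, 50 °C) should place the double bond between C5 and C1, because C4 is quaternary and elimination towards Cb would give a strained alkylidenecyclopropane, and would return 23.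

3. Step 15. The chloroiminium reagent may react with the enolisable C1 ketone (chloroformylation), the second formylation may stall, and the free triphenol may oxidise in air. Fallback (sets out from 26, returns at 29): formylation before debenzylation instead of after it. Rieche formylation of the tris(benzyl ether) 26 (Cl2CHOMe, SnCl4, CH2Cl2, −78 → 0 °C; aqueous HCl work-up, which also cleaves the dioxolane) would give 2,4,6-tris(benzyloxy)-5-{(1S)-3-methyl-1-[(1R,2R)-1-methyl-2-[(1R,3R)-2,2-dimethyl-3-(3-oxobutyl)cyclopropyl]-3-oxocyclopentyl]butyl}benzene-1,3-dicarbaldehyde F5. Debenzylation with BCl3 and pentamethylbenzene (CH2Cl2, −78 °C) would then give 29; any material already partly debenzylated in the formylation converges at this point.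

Further compounds

F1 | step 3 | 5,7-bis(benzyloxy)-4-isobutylcoumarin | CC(C)CC1=CC(=O)Oc2cc(OCc3ccccc3)cc(OCc3ccccc3)c12
F2 | step 3 | (4S)-5,7-bis(benzyloxy)-4-isobutylchroman-2-one | O=C1Oc2cc(OCc3ccccc3)cc(OCc3ccccc3)c2[C@@H](CC(C)C)C1
F3 | step 3 | (3S,4S)-3-allyl-5,7-bis(benzyloxy)-4-isobutylchroman-2-one (trans) | O=C1Oc2cc(OCc3ccccc3)cc(OCc3ccccc3)c2[C@@H](CC(C)C)[C@@H]1CC=C
F4 | step 11 | (2R)-1-{(1S,3R)-2,2-dimethyl-3-[2-(2-methyl-1,3-dioxolan-2-yl)ethyl]cyclopropyl}-2-methyl-2-{(1S)-3-methyl-1-[2,4,6-tris(benzyloxy)phenyl]butyl}cyclopentan-1-ol (carbinol configuration undefined) | CC1(CC[C@@H]2[C@H](C3(O)CCC[C@]3(C)[C@H](CC(C)C)c3c(OCc4ccccc4)cc(OCc4ccccc4)cc3OCc3ccccc3)C2(C)C)OCCO1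
F5 | step 15 | 2,4,6-tris(benzyloxy)-5-{(1S)-3-methyl-1-[(1R,2R)-1-methyl-2-[(1R,3R)-2,2-dimethyl-3-(3-oxobutyl)cyclopropyl]-3-oxocyclopentyl]butyl}benzene-1,3-dicarbaldehyde | CC(=O)CC[C@@H]1[C@H]([C@H]2C(=O)CC[C@]2(C)[C@H](CC(C)C)c2c(OCc3ccccc3)c(C=O)c(OCc3ccccc3)c(C=O)c2OCc2ccccc2)C1(C)C
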